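## Structural features

Compound 20 consists of two saturated six-membered rings, an oxane (O1, C2–C6) and a cyclohexane (C1'–C6'). They share no atom and are joined only by the C6–C1' bond, and both ends of that bond are fully substituted and oxygenated (O1 and CH3 on C6, OH on C1'). The oxane is a doubly tertiary ether (gem-dimethyl C2, quaternary C6). Its chair holds C3–Br and the carbocycle equatorial and C5–OH and C6–CH3 axial, while the cyclohexane chair holds the oxanyl group, C5'–Br and C4'–Cl equatorial and C1'–OH and C4'–CH3 axial. Of the six stereocentres, C5, C6 and C1' form a contiguous triad, C4' and C5' a vicinal pair, and C3 stands alone, 1,3 to C5.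

The fragile groups are:
- the tertiary chloride;
- the two secondary bromides, each next to a hetero-substituted tertiary carbon (base closes epoxides or eliminates, reducing metals cause β-elimination);
- the tertiary carbinol beside quaternary C6 (pinacol-type shifts under strong acid).

The first real difficulty is C1'. It is flanked by two methylene groups (C2', C6') and is stereogenic only because C4'/C5' differ from C3', so no local reagent approach can set it and it cannot pass stereochemical information to C6. The second difficulty is the dihalide. With the tert-butyl-like oxanyl group locked equatorial, Markovnikov trans-diaxial addition of Br+/Cl– to a C4'=C5' alkene would put bromine syn and chlorine anti to the C1' hydroxyl. That is the reverse of 20, so the bromonium ion has to be forced onto the face anti to that hydroxyl.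

The key step exploits the 1,4-relation in the carbocycle between C1', which bears an oxygen and the acyl-level carbon C6, and the methyl-bearing C4'. With a C4'=C5' alkene in place this is the pattern of a para adduct of a 2-methyl diene to a 1-oxy-1-acyl alkene, C1' being the spiro atom of a chiral dioxolanone.

## Logic of the disconnections

**20 ⇒ 19 ⇒ 18.** After removal of the O5 silyl group (20 ⇒ 19), the C4'–Cl bond is cut and C4' is tied to the C1' oxygen (called O7 while it bridges).
- Reason: direct bromochlorination of a cyclohexene would favour the wrong face pair, whereas a bridge on the hydroxyl face marks exactly the position the chloride must take.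
- Gain: the tertiary chloride and the free C1' carbinol vanish until the end, and C4' becomes a consequence of C1'.
- Demand: the forward step must ionise C4'–O7 only, beside the O1–C2 ether, and deliver chloride with retention through the C5' bromine.

**18 ⇒ 17.** O1–C2 and C3–Br are cut together.
- Reason: they are anti across a former C2=C3 alkene, and the equatorial bromide is what a chair-like 6-endo closure delivers.
- Gain: the oxane ring, the hindered ether bond and the C3 stereocentre are replaced by a plain trisubstituted alkene.
- Demand: the crowded C6 hydroxyl must attack C2 rather than C3, no other alkene or free hydroxyl may be present, and C6 must already be correct because it dictates C3.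

**17 ⇒ 16.** The C6–CH3 bond is cut.
- Reason: C6 then becomes a ketone whose only stereochemical neighbour of use is C5.
- Gain: the quaternary centre is reduced to a carbonyl group.
- Demand: methyl addition must follow the non-chelated (polar Felkin–Anh) mode, which requires a bulky, non-coordinating O5 group and a non-basic methyl donor.

**16 ⇒ 15 ⇒ 13.** After the silyl group, the C5–O bond is cut.
- Reason: C1' is quaternary, so the ketone can enolise only towards C5.
- Gain: an achiral side chain.
- Demand: the carbocycle gives no facial bias, so the oxygen must come from an enantiopure reagent. Any epimer formed is a separable diastereomer.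

**13 ⇒ 10 + 11.** The C5–C6 bond is cut.
- Reason: C6 is at the acid oxidation level after the cycloaddition, and the six carbons C2–C5 plus both C2 methyl groups are available in one purchasable piece.
- Gain: full convergence with no extra chain building.
- Demand: acylation must stop at the ketone, and the organometallic reagent must leave the secondary bromide alone.

**10 ⇒ 9 ⇒ 8.** After the amide/ester exchange, C4'–O7 and C5'–Br are cut.
- Reason: only the bromonium ion anti to the C1' hydroxyl can be captured across the ring, so C1' alone fixes C4' and C5'.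
- Gain: two stereocentres and one ring are removed. In the forward sense the bridge also protects the alkene and the carbinol through six steps.
- Demand: the hydroxyl must beat the C6 carbonyl oxygen as internal nucleophile, hence the ester stage.

**8 ⇒ 7 ⇒ 5 + 6.** After reinstalling the acetal, C2'–C3' and C1'–C6' are cut.
- Reason: this is the only point at which C1' can be given an absolute configuration, because the ring alkene that makes it stereogenic is created in the same event.
- Gain: the carbocycle, two skeletal bonds and the C1' stereocentre.
- Demand: addition anti to the acetal substituent and para orientation.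
- Configuration check: (S)-5 with anti addition gives (2S,5R)-7, and its spiro carbon maps onto (1'R) of 20, so the L-series precursor is the right one.

**5 ⇒ 4 ⇒ 3 ⇒ 1 + 2.** The exocyclic alkene is traced to a C–H/C–Br pair and the acetal C–O bonds are cut.
- Reason: the original stereocentre of 1 induces the acetal centre and is then sacrificed.
- Gain: two bulk chemicals.
- Demand: 3 must be freed of its trans isomer, since the acetal carbon alone carries the chirality onward.

## Other disconnections considered

**Alternative 1:** The cut is at C4'–Cl and C5'–Br, made late, with chloride replaced by a temporary C4'–O bond to the C1' oxygen.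
- Forward step: the finished oxane bearing a cyclohexenol, A2 (O5 as acetate), would meet an electrophilic bromine source. The bromonium ion anti to the C1' hydroxyl would be opened across the ring at C4' to give the 7-oxabicyclo[2.2.1]heptane A1, to be unlocked later by a chloride Lewis acid.
- In its favour: geometry allows only one diastereomer, so C5' is certain and the C4' face is marked.
- Against it here: it forms no skeletal bond and no ring of 20, and it leaves the origin of C1' open. Placed late, it obliges the C4'=C5' alkene and a separately protected C1' hydroxyl to survive the whole oxane construction, which excludes electrophilic bromine for C3 and any alkene oxidation in the side chain.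
- Structure: A1 differs from 18 only in the O5 group.
- Mechanism: on control of the dihalide this alternative is the equal of the chosen plan, which has taken the same relay in as step 6. The unlocking problem (bridge versus O1–C2) is also the same.
- Where it is better: the bridge and its bromide never meet Grignard, amide-base or organocerium reagents.
- Step economy: the early placement is better, since the bridge replaces protecting-group steps and permits a two-step oxane synthesis. As the central disconnection the alternative simplifies too little.

**Alternative 2:** The cuts are C5–C6 and C2–C3.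
- Forward step: a Lewis acid would ionise the siloxy acetal A5 to an alkoxy-substituted oxyallyl cation, which would add across C2/C5 of 2,5-dimethylfuran A4 to give the 8-oxabicyclo[3.2.1]octenone A3.
- In its favour: O1 arrives with both tertiary C–O bonds already made. On this point it is better than the chosen plan, whose step 12 must forge O1–C2 between crowded centres. C5–O and C6 are set together in a rigid bicycle under auxiliary control, and the count of two C–C bonds and one ring equals that of the Diels–Alder step.
- Against it here:
  - The etheno bridge must be cleaved into two unlike stubs, one reduced to the second C2 methyl and the other grown into the whole carbocycle.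
  - C1', the hardest centre, is postponed without any handle.
  - The C4 carbonyl must be deleted next to a newly installed C3 bromide.
  - The 2,5-dimethyl substitution should slow the cycloaddition and favour stepwise alkylation of the furan.
- Comparison: it solves the ether and C5/C6 more elegantly, but it leaves C1', C4', C5' and seven carbons still to be introduced, so it should be clearly longer.

**Alternative 3:** The cut is O1–C6.
- Forward step: under acid the tertiary C2 hydroxyl of the bromohydrin A7 would attack C6 of the C6/C1' spiro epoxide in a 6-exo mode with inversion, giving A6 and freeing the C1' hydroxyl.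
- In its favour: a stereospecific substitution would set C6 and reveal C1' in one event, C3 would come from a defined bromohydrin, and no bromonium regiochemistry arises. In principle this is better than the model-based control of steps 11 and 12.
- Against it here:
  - A7 needs a tetrasubstituted epoxide of defined configuration at both carbons. Its parent alkene C6=C1' has an E/Z geometry that differs only through the remote ring alkene, which also competes for the oxidant.
  - Substitution at a fully substituted carbon by a tertiary alcohol is likely to be cation-like. C1', having no adjacent oxygen, should ionise more readily than C6, which invites 7-endo closure or ring-contracting shifts.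
- Comparison: step counts should be similar. The closure is mechanistically cleaner on paper, but the source of the C1'/C6 configuration is much weaker than an auxiliary-controlled cycloaddition.

Key step: step 4

Remark on the chemistry: the antipode of the camphor-derived oxaziridine in step 9 is not assigned in advance, and both antipodes are equally purchasable. O7 denotes the C1' oxygen while it bridges to C4'.

## Steps

Step 1
Reactants: 1 L-lactic acid; 2 pivalaldehyde
Product: 3 (2S,5S)-2-tert-butyl-5-methyl-1,3-dioxolan-4-one (cis)
Conditions: p-TsOH·H2O (cat.), H2SO4 (cat.), pentane, reflux, Dean–Stark; recrystallisation from pentane, –78 °C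
Reagents that add atoms: none
Why: Acid-catalysed acetalisation of an α-hydroxy acid (self-regeneration-of-stereocentres acetal); the C5 methyl group directs the new acetal centre mainly cis, and crystallisation should remove the trans isomer, which matters because only the acetal carbon carries chirality beyond step 3.

Step 2
Reactants: 3 (2S,5S)-2-tert-butyl-5-methyl-1,3-dioxolan-4-one
Product: 4 (2R,5R)-5-bromo-2-tert-butyl-5-methyl-1,3-dioxolan-4-one (Br trans to tert-butyl)
Conditions: NBS, AIBN (cat.), PhCF3, 85 °C
Reagents that add atoms: N-bromosuccinimide, O=C1CCC(=O)N1Br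
Why: Wohl–Ziegler-type radical bromination at the captodatively stabilised C5–H; bromine should enter anti to tert-butyl, but this centre is erased in step 3 while the acetal centre is untouched.

Step 3
Reactants: 4 (2R,5R)-5-bromo-2-tert-butyl-5-methyl-1,3-dioxolan-4-one
Product: 5 (S)-2-tert-butyl-5-methylene-1,3-dioxolan-4-one
Conditions: Et3N, Et2O, 0 °C → rt
Reagents that add atoms: none
Why: E2 dehydrobromination of a tertiary α-bromo lactone towards its only β-hydrogens (the methyl group) gives the exocyclic alkene; the acetal stereocentre is not involved.

Step 4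
Reactants: 5 (S)-2-tert-butyl-5-methylene-1,3-dioxolan-4-one; 6 isoprene
Product: 7 (2S,5R)-2-tert-butyl-8-methyl-1,3-dioxaspiro[4.5]dec-7-en-4-one (para adduct, C6' trans to tert-butyl)
Conditions: 6 (excess), BHT (cat.), toluene, sealed tube, 110 °C; separation from the meta isomer
Reagents that add atoms: none
Why: Concerted, suprafacial, normal-electron-demand [4π+2π] cycloaddition (Diels–Alder reaction) of s-cis 6 to the exocyclic alkene of 5; the closest known reaction type is the thermal Diels–Alder reaction of chiral 5-methylene-1,3-dioxolan-4-ones used as α-hydroxyacrylate equivalents. The cyclohexene ring is closed intermolecularly by simultaneous formation of C2'–C3' (from the =CH2 of 5) and C1'–C6', so that C1' becomes the spiro atom already carrying its oxygen and the future C6 carbonyl. The one new stereocentre, C1', is controlled by the acetal tert-butyl group, which shields one face of the flat dioxolanone: the diene adds anti to it, C6' ends trans and C2' cis to tert-butyl, which is (5R) in 7 and maps onto (1'R) of 20. Because both termini of 6 are unsubstituted, endo and exo approaches give the same product, so only face and orientation count. The lactone carbonyl places the larger LUMO coefficient on the =CH2 carbon, which pairs with C1 of 6 (larger HOMO coefficient, next to the methyl-bearing carbon) to give the para adduct, the minor meta isomer being removed by chromatography or crystallisation. Thermal conditions with a radical inhibitor are preferred to strong Lewis acids because 5 is an acid-labile acylal and both partners polymerise.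

Step 5
Reactants: 7 (2S,5R)-2-tert-butyl-8-methyl-1,3-dioxaspiro[4.5]dec-7-en-4-one
Product: 8 methyl (1R)-1-hydroxy-4-methylcyclohex-3-ene-1-carboxylate
Conditions: K2CO3 (cat.), MeOH, 0 °C → rt
Reagents that add atoms: methanol, CO
Why: Base-catalysed transesterification opens the acylal and the resulting hemiacetal alkoxide collapses to pivalaldehyde; the C1'–O bond is never broken, so the configuration is retained.

Step 6
Reactants: 8 methyl (1R)-1-hydroxy-4-methylcyclohex-3-ene-1-carboxylate
Product: 9 methyl (1R,3S,4S)-3-bromo-4-methyl-7-oxabicyclo[2.2.1]heptane-1-carboxylate (3-endo-bromide)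
Conditions: NBS, CH2Cl2, 0 °C, dark
Reagents that add atoms: N-bromosuccinimide, O=C1CCC(=O)N1Br
Why: Transannular bromoetherification of a cyclohex-3-enol to a 7-oxabicyclo[2.2.1]heptane: only the bromonium ion anti to the axial C1' hydroxyl can be opened internally, at tertiary C4' (Markovnikov), while the other one reverts, so anti addition fixes C5'–Br (S, endo) and C4'–O (S) from C1' alone. The bridge also masks the alkene and the carbinol for steps 7–12, and the ester stage is chosen because its carbonyl oxygen is a poor rival nucleophile.

Step 7
Reactants: 9 methyl (1R,3S,4S)-3-bromo-4-methyl-7-oxabicyclo[2.2.1]heptane-1-carboxylate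
Product: 10 (1R,3S,4S)-3-bromo-N-methoxy-N,4-dimethyl-7-oxabicyclo[2.2.1]heptane-1-carboxamide
Conditions: MeNH(OMe)·HCl, i-PrMgCl, THF, –20 → 0 °C
Reagents that add atoms: N,O-dimethylhydroxylamine hydrochloride, CNOC.Cl
Why: Aminolysis of an α-alkoxy ester by the magnesium amide (first half of a Weinreb ketone synthesis); the tied-back bridgehead keeps the carbonyl accessible, and an alkylmagnesium chloride should not exchange with a secondary alkyl bromide at this temperature.

Step 8
Reactants: 10 (1R,3S,4S)-3-bromo-N-methoxy-N,4-dimethyl-7-oxabicyclo[2.2.1]heptane-1-carboxamide; 11 5-bromo-2-methylpent-2-ene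
Product: 13 1-[(1R,3S,4S)-3-bromo-4-methyl-7-oxabicyclo[2.2.1]heptan-1-yl]-5-methylhex-4-en-1-one, via 4-methylpent-3-enylmagnesium bromide 12 (not isolated)
Conditions: 11, Mg, THF; then 10, THF, 0 °C; 1 M HCl
Reagents that add atoms: none
Why: Weinreb ketone synthesis: the chelated tetrahedral adduct survives until work-up, so acylation stops at the ketone. One step forms C5–C6 and brings in C2–C5 with both C2 methyl groups.

Step 9
Reactants: 13 1-[(1R,3S,4S)-3-bromo-4-methyl-7-oxabicyclo[2.2.1]heptan-1-yl]-5-methylhex-4-en-1-one
Product: 15 (2R)-1-[(1R,3S,4S)-3-bromo-4-methyl-7-oxabicyclo[2.2.1]heptan-1-yl]-2-hydroxy-5-methylhex-4-en-1-one, via potassium Z-enolate 14 (not isolated)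
Conditions: KHMDS, THF, –78 °C; (camphorsulfonyl)oxaziridine (the antipode that gives 15, chosen by trial), –78 °C; AcOH
Reagents that add atoms: (10-camphorsulfonyl)oxaziridine (the structure does not show its hand), CC1(C)C2CCC13CS(=O)(=O)N4OC34C2
Why: Davis oxidation of a ketone enolate: C1' is quaternary, so only C5 can be deprotonated, and the bulky acyl substituent enforces the Z(O)-enolate. The carbocycle offers no facial bias, so C5 (R) is set by the enantiopure reagent, alkenes are not touched, and any (5S) epimer is a separable diastereomer.

Step 10
Reactants: 15 (2R)-1-[(1R,3S,4S)-3-bromo-4-methyl-7-oxabicyclo[2.2.1]heptan-1-yl]-2-hydroxy-5-methylhex-4-en-1-one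
Product: 16 (2R)-1-[(1R,3S,4S)-3-bromo-4-methyl-7-oxabicyclo[2.2.1]heptan-1-yl]-2-[(tert-butyldimethylsilyl)oxy]-5-methylhex-4-en-1-one
Conditions: TBSCl, imidazole, DMF, rt
Reagents that add atoms: tert-butyldimethylsilyl chloride, CC(C)(C)[Si](C)(C)Cl
Why: Standard silylation under mild base that should neither epimerise C5 nor touch the bridge; the bulky non-chelating group serves as the large substituent in step 11 and keeps O5 out of step 12.

Step 11
Reactants: 16 (2R)-1-[(1R,3S,4S)-3-bromo-4-methyl-7-oxabicyclo[2.2.1]heptan-1-yl]-2-[(tert-butyldimethylsilyl)oxy]-5-methylhex-4-en-1-one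
Product: 17 (2S,3R)-2-[(1R,3S,4S)-3-bromo-4-methyl-7-oxabicyclo[2.2.1]heptan-1-yl]-3-[(tert-butyldimethylsilyl)oxy]-6-methylhept-5-en-2-ol
Conditions: MeLi, CeCl3, THF, –78 °C; aq NH4Cl
Reagents that add atoms: methyllithium, [Li]C
Why: Organocerium (Imamoto) 1,2-addition to a hindered, enolisable ketone under polar Felkin–Anh control: C5–OTBS stands perpendicular to C=O and anti to the incoming methyl while C5–H lies next to the bulky bicyclic group, which gives (6S), i.e. O5 and O6 syn in the C1'–C6–C5–C4 zigzag. The low basicity should suppress enolisation, and the cold quench should prevent silyl migration.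

Step 12
Reactants: 17 (2S,3R)-2-[(1R,3S,4S)-3-bromo-4-methyl-7-oxabicyclo[2.2.1]heptan-1-yl]-3-[(tert-butyldimethylsilyl)oxy]-6-methylhept-5-en-2-ol
Product: 18 (2S,3R,5R)-5-bromo-2-[(1R,3S,4S)-3-bromo-4-methyl-7-oxabicyclo[2.2.1]heptan-1-yl]-3-[(tert-butyldimethylsilyl)oxy]-2,6,6-trimethyloxane
Conditions: 2,4,4,6-tetrabromocyclohexa-2,5-dienone (TBCO), MeNO2, 0 °C → rt
Reagents that add atoms: 2,4,4,6-tetrabromocyclohexa-2,5-dien-1-one, O=C1C(Br)=CC(Br)(Br)C=C1Br
Why: 6-endo (Markovnikov) bromoetherification of a bishomoallylic tertiary alcohol onto a prenyl-type alkene, the reaction type known for the 3-bromo-2,2-dimethyloxane rings of marine terpenoids. Anti addition places C3–Br equatorial in a chair transition state, and only the chair with the bicyclic group equatorial (C6–CH3 and C5–OTBS axial) avoids a prohibitive 1,3-diaxial contact with a C2 methyl, which sets C3 (R).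

Step 13
Reactants: 18 (2S,3R,5R)-5-bromo-2-[(1R,3S,4S)-3-bromo-4-methyl-7-oxabicyclo[2.2.1]heptan-1-yl]-3-[(tert-butyldimethylsilyl)oxy]-2,6,6-trimethyloxane
Product: 19 (1R,3S,4S)-3-bromo-1-[(2S,3R,5R)-5-bromo-3-[(tert-butyldimethylsilyl)oxy]-2,6,6-trimethyloxan-2-yl]-4-chloro-4-methylcyclohexan-1-ol
Conditions: TiCl4, CH2Cl2, –78 °C; aq NaHCO3
Reagents that add atoms: titanium tetrachloride, Cl[Ti](Cl)(Cl)Cl
Why: Lewis acid cleavage of a strained tertiary bridging ether by halide with anchimeric assistance: titanium binds the exposed O7, and the C4'–O7 bond, anti to C5'–Br, ionises to the bromonium ion on the face anti to O7. Chloride enters at tertiary C4' from the O7 side, giving net retention (4'S) and a ring that relaxes to the diequatorial dihalide. C1'–O7 should hold because a cation at C1' is destabilised by the adjacent C6–O1, and O1 is unstrained and buried between two quaternary carbons.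

Step 14
Reactants: 19 (1R,3S,4S)-3-bromo-1-[(2S,3R,5R)-5-bromo-3-[(tert-butyldimethylsilyl)oxy]-2,6,6-trimethyloxan-2-yl]-4-chloro-4-methylcyclohexan-1-ol
Product: 20 (1R,3S,4S)-3-bromo-1-[(2S,3R,5R)-5-bromo-3-hydroxy-2,6,6-trimethyloxan-2-yl]-4-chloro-4-methylcyclohexan-1-ol (CNP0244614.1)
Conditions: HF·pyridine, THF, 0 °C → rt
Reagents that add atoms: none
Why: Fluoride-driven desilylation in a weakly acidic medium, chosen over basic fluoride so that no alkoxide is formed that could eliminate or displace the halides; no stereocentre is touched.

## Compound list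

1 | L-lactic acid | C[C@H](O)C(=O)O | starting material
2 | pivalaldehyde | CC(C)(C)C=O | starting material
3 | (2S,5S)-2-tert-butyl-5-methyl-1,3-dioxolan-4-one | C[C@@H]1O[C@H](C(C)(C)C)OC1=O | intermediate
4 | (2R,5R)-5-bromo-2-tert-butyl-5-methyl-1,3-dioxolan-4-one | C[C@]1(Br)O[C@H](C(C)(C)C)OC1=O | intermediate
5 | (S)-2-tert-butyl-5-methylene-1,3-dioxolan-4-one | C=C1O[C@H](C(C)(C)C)OC1=O | intermediate
6 | isoprene | C=CC(C)=C | starting material
7 | (2S,5R)-2-tert-butyl-8-methyl-1,3-dioxaspiro[4.5]dec-7-en-4-one | CC1=CC[C@@]2(CC1)O[C@H](C(C)(C)C)OC2=O | intermediate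
8 | methyl (1R)-1-hydroxy-4-methylcyclohex-3-ene-1-carboxylate | COC(=O)[C@@]1(O)CCC(C)=CC1 | intermediate
9 | methyl (1R,3S,4S)-3-bromo-4-methyl-7-oxabicyclo[2.2.1]heptane-1-carboxylate | COC(=O)[C@@]1(O2)CC[C@@]2(C)[C@@H](Br)C1 | intermediate
10 | (1R,3S,4S)-3-bromo-N-methoxy-N,4-dimethyl-7-oxabicyclo[2.2.1]heptane-1-carboxamide | CON(C)C(=O)[C@@]1(O2)CC[C@@]2(C)[C@@H](Br)C1 | intermediate
11 | 5-bromo-2-methylpent-2-ene | CC(C)=CCCBr | starting material
12 | 4-methylpent-3-enylmagnesium bromide | CC(C)=CCC[Mg]Br | intermediate
13 | 1-[(1R,3S,4S)-3-bromo-4-methyl-7-oxabicyclo[2.2.1]heptan-1-yl]-5-methylhex-4-en-1-one | CC(C)=CCCC(=O)[C@@]1(O2)CC[C@@]2(C)[C@@H](Br)C1 | intermediate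
14 | potassium (Z)-enolate of 13 | CC(C)=CC/C=C(\[O-])[C@@]1(O2)CC[C@@]2(C)[C@@H](Br)C1.[K+] | intermediate
15 | (2R)-1-[(1R,3S,4S)-3-bromo-4-methyl-7-oxabicyclo[2.2.1]heptan-1-yl]-2-hydroxy-5-methylhex-4-en-1-one | CC(C)=CC[C@@H](O)C(=O)[C@@]1(O2)CC[C@@]2(C)[C@@H](Br)C1 | intermediate
16 | (2R)-1-[(1R,3S,4S)-3-bromo-4-methyl-7-oxabicyclo[2.2.1]heptan-1-yl]-2-[(tert-butyldimethylsilyl)oxy]-5-methylhex-4-en-1-one | CC(C)=CC[C@@H](O[Si](C)(C)C(C)(C)C)C(=O)[C@@]1(O2)CC[C@@]2(C)[C@@H](Br)C1 | intermediate
17 | (2S,3R)-2-[(1R,3S,4S)-3-bromo-4-methyl-7-oxabicyclo[2.2.1]heptan-1-yl]-3-[(tert-butyldimethylsilyl)oxy]-6-methylhept-5-en-2-ol | CC(C)=CC[C@@H](O[Si](C)(C)C(C)(C)C)[C@](C)(O)[C@@]1(O2)CC[C@@]2(C)[C@@H](Br)C1 | intermediate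
18 | (2S,3R,5R)-5-bromo-2-[(1R,3S,4S)-3-bromo-4-methyl-7-oxabicyclo[2.2.1]heptan-1-yl]-3-[(tert-butyldimethylsilyl)oxy]-2,6,6-trimethyloxane | CC1(C)O[C@](C)([C@@]2(O3)CC[C@@]3(C)[C@@H](Br)C2)[C@H](O[Si](C)(C)C(C)(C)C)C[C@H]1Br | intermediate
19 | (1R,3S,4S)-3-bromo-1-[(2S,3R,5R)-5-bromo-3-[(tert-butyldimethylsilyl)oxy]-2,6,6-trimethyloxan-2-yl]-4-chloro-4-methylcyclohexan-1-ol | CC1(C)O[C@](C)([C@@]2(O)CC[C@](C)(Cl)[C@@H](Br)C2)[C@H](O[Si](C)(C)C(C)(C)C)C[C@H]1Br | intermediate
20 | (1R,3S,4S)-3-bromo-1-[(2S,3R,5R)-5-bromo-3-hydroxy-2,6,6-trimethyloxan-2-yl]-4-chloro-4-methylcyclohexan-1-ol | CC1(C)O[C@](C)([C@@]2(O)CC[C@](C)(Cl)[C@@H](Br)C2)[C@H](O)C[C@H]1Br | target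

## Step count and least certain steps

Total step count: 14. Longest linear sequence: 14 steps (1 → 20); 2, 6 and 11 enter as purchased.

**Step 4 (key step).** The most likely failure is incomplete para orientation. The methyl group polarises the diene only weakly, so the meta mode of addition competes under purely thermal conditions. Thermal polymerisation of either partner and some attack syn to the tert-butyl group are further losses.

The fallback keeps the same dienophile and the same two ring bonds but uses a strongly polarised diene. It sets out from 5, and cycloaddition with 2-(trimethylsilyloxy)buta-1,3-diene should give the silyl enol ether spiro adduct F1. CsF/PhNTf2 would convert it regiospecifically into the enol triflate F2, never passing through the free ketone, in which C1' would cease to be stereogenic. A Negishi methylation (MeZnCl, Pd(PPh3)4, THF) then comes back to the route at 7.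

**Step 9.** The most likely failure is insufficient facial discrimination of the enolate. The carbocycle gives no bias, and the induction of the oxaziridine depends on the enolate substituents. Warming before the quench could also start an α-ketol shift.

The fallback replaces reagent control by separation and invertive recycling. It sets out from 13: after the hydroxylation the epimers are separated, and the (5S)-hydroxy ketone F3 is subjected to a Mitsunobu reaction with 4-nitrobenzoic acid to give the (5R)-4-nitrobenzoate F4. Brief methanolysis of F4 (K2CO3, MeOH, 0 °C) comes back at 15.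

**Step 11.** The most likely failures are erosion of Felkin–Anh control through coordination of the metal to O5 or O7, enolisation with loss of C5 integrity, and O5→O6 silyl migration in the alkoxide.

The fallback sets C6 inside the ring instead, and it bypasses step 12 as well. It sets out from 16 and runs as follows:
- Shi epoxidation with the L-series (ent) ketone should give the (3S)-epoxy ketone F5.
- Li2NiBr4 in THF should open F5 at the secondary carbon with inversion to the bromohydrin ketone F6.
- CSA in MeOH should close F6 to the cyclic methyl ketal F7.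
- AlMe3 in CH2Cl2 should methylate the derived oxocarbenium ion. In that ion, A(1,2) strain with the bicyclic group holds C5–OTBS pseudoaxial, so axial attack anti to it comes back at 18.

**Step 12.** The most likely failures are closure in the 5-exo mode at the less hindered C3, participation of the silyl ether oxygen, and sluggish attack by the very crowded C6 hydroxyl.

The fallback separates ring closure from bromination. It sets out from 17, where reversible, strongly Markovnikov mercuricyclisation (Hg(OCOCF3)2, MeNO2, then aq KBr) should give the equatorial organomercuric bromide F8. Electrophilic bromodemercuration with retention (Br2, pyridine, dark) then comes back at 18.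

**Step 13.** Several things can go wrong:
- ionisation of the wrong C–O bond, either O1–C2, which is also tertiary and anti to a bromine, or C1'–O7 followed by a pinacol-type shift;
- proton loss instead of chloride capture;
- chloride entry at C5', which gives the diaxial constitutional isomer (a thermal diaxial-to-diequatorial dihalide rearrangement should correct this last case).

The fallback removes the competing β-bromo ether by changing the order of events. It sets out from 17, where TiCl4 with 2,6-di-tert-butyl-4-methylpyridine at –78 °C, anchored on the C6 alkoxide and so chelated to O7, should open the bridge to the bromochloro diol F9. TBCO closure of F9 onto the prenyl alkene comes back at 19, at the price of a second free tertiary hydroxyl during that closure.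

## Further compounds

F1 | step 4 | (2S,5R)-2-tert-butyl-8-(trimethylsilyloxy)-1,3-dioxaspiro[4.5]dec-7-en-4-one | C[Si](C)(C)OC1=CC[C@@]2(CC1)O[C@H](C(C)(C)C)OC2=O
F2 | step 4 | (2S,5R)-2-tert-butyl-4-oxo-1,3-dioxaspiro[4.5]dec-7-en-8-yl trifluoromethanesulfonate | O=S(=O)(OC1=CC[C@@]2(CC1)O[C@H](C(C)(C)C)OC2=O)C(F)(F)F
F3 | step 9 | (2S)-1-[(1R,3S,4S)-3-bromo-4-methyl-7-oxabicyclo[2.2.1]heptan-1-yl]-2-hydroxy-5-methylhex-4-en-1-one | CC(C)=CC[C@H](O)C(=O)[C@@]1(O2)CC[C@@]2(C)[C@@H](Br)C1
F4 | step 9 | (2R)-1-[(1R,3S,4S)-3-bromo-4-methyl-7-oxabicyclo[2.2.1]heptan-1-yl]-5-methyl-1-oxohex-4-en-2-yl 4-nitrobenzoate | CC(C)=CC[C@@H](OC(=O)c1ccc(cc1)[N+](=O)[O-])C(=O)[C@@]1(O2)CC[C@@]2(C)[C@@H](Br)C1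
F5 | step 11 | (2R)-1-[(1R,3S,4S)-3-bromo-4-methyl-7-oxabicyclo[2.2.1]heptan-1-yl]-2-[(tert-butyldimethylsilyl)oxy]-3-[(2S)-3,3-dimethyloxiran-2-yl]propan-1-one | CC1(C)O[C@H]1C[C@@H](O[Si](C)(C)C(C)(C)C)C(=O)[C@@]2(O3)CC[C@@]3(C)[C@@H](Br)C2
F6 | step 11 | (2R,4R)-4-bromo-1-[(1R,3S,4S)-3-bromo-4-methyl-7-oxabicyclo[2.2.1]heptan-1-yl]-2-[(tert-butyldimethylsilyl)oxy]-5-hydroxy-5-methylhexan-1-one (open form of the hemiketal) | CC(C)(O)[C@H](Br)C[C@@H](O[Si](C)(C)C(C)(C)C)C(=O)[C@@]1(O2)CC[C@@]2(C)[C@@H](Br)C1
F7 | step 11 | (3R,5R)-5-bromo-2-[(1R,3S,4S)-3-bromo-4-methyl-7-oxabicyclo[2.2.1]heptan-1-yl]-3-[(tert-butyldimethylsilyl)oxy]-2-methoxy-6,6-dimethyloxane (axial methoxy anomer) | CC1(C)O[C@](OC)([C@@]2(O3)CC[C@@]3(C)[C@@H](Br)C2)[C@H](O[Si](C)(C)C(C)(C)C)C[C@H]1Br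
F8 | step 12 | bromo{(3R,5R,6S)-6-[(1R,3S,4S)-3-bromo-4-methyl-7-oxabicyclo[2.2.1]heptan-1-yl]-5-[(tert-butyldimethylsilyl)oxy]-2,2,6-trimethyloxan-3-yl}mercury (equatorial C–Hg) | CC1(C)O[C@](C)([C@@]2(O3)CC[C@@]3(C)[C@@H](Br)C2)[C@H](O[Si](C)(C)C(C)(C)C)C[C@H]1[Hg]Br
F9 | step 13 | (1R,3S,4S)-3-bromo-1-[(2S,3R)-3-[(tert-butyldimethylsilyl)oxy]-2-hydroxy-6-methylhept-5-en-2-yl]-4-chloro-4-methylcyclohexan-1-ol | CC(C)=CC[C@@H](O[Si](C)(C)C(C)(C)C)[C@](C)(O)[C@@]1(O)CC[C@](C)(Cl)[C@@H](Br)C1
A1 | alternative 1 | bromo oxa-bridged bicycle with finished oxane, O5 acetate | CC1(C)O[C@](C)([C@@]2(O3)CC[C@@]3(C)[C@@H](Br)C2)[C@H](OC(C)=O)C[C@H]1Br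
A2 | alternative 1 | bromo oxane with C1' carbinol and C4'=C5' cyclohexene, O5 acetate | CC1(C)O[C@](C)([C@@]2(O)CCC(C)=CC2)[C@H](OC(C)=O)C[C@H]1Br
A3 | alternative 2 | 1,5-dimethyl-2-[(S)-1-phenylethoxy]-8-oxabicyclo[3.2.1]oct-6-en-3-one | C[C@@]12C=C[C@@](C)(O1)[C@H](O[C@@H](C)c1ccccc1)C(=O)C2
A4 | alternative 2 | 2,5-dimethylfuran | Cc1ccc(C)o1
A5 | alternative 2 | 3-methoxy-3-[(S)-1-phenylethoxy]-2-(triethylsilyloxy)prop-1-ene (mixed acetal, acetal carbon undefined) | C=C(O[Si](CC)(CC)CC)C(OC)O[C@@H](C)c1ccccc1
A6 | alternative 3 | bromo oxane with C1' carbinol and cyclohexene, O5 TBS ether | CC1(C)O[C@](C)([C@@]2(O)CCC(C)=CC2)[C@H](O[Si](C)(C)C(C)(C)C)C[C@H]1Br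
A7 | alternative 3 | bromohydrin bearing the C6/C1' spiro epoxide (1-oxaspiro[2.5]oct-5-ene), O5 TBS ether | CC(C)(O)[C@H](Br)C[C@@H](O[Si](C)(C)C(C)(C)C)[C@@]1(C)O[C@@]12CCC(C)=CC2
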